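**Retrosynthetic overview**

1. Daucane numbering is used: five-membered ring C1–C5, seven-membered ring C1 and C5–C10, CH3 on C1, isopropyl on C4, C14H2–O on C8. The vanillate C14–O bond is made last (Mitsunobu) from vanillic acid and (R)-dauca-4,8-dien-14-ol.
2. Feature: the only stereocentre, quaternary C1, carries CH3, C5 and two three-carbon arms (C2–C3–C4 in the five-membered ring; C10–C9 plus one terminal carbon towards the seven-membered ring). It is therefore a prochiral carbon bearing two allyl groups and a formyl carbon in disguise.
3. Key disconnection C4–C5: an enantioselective desymmetrising rhodium hydroacylation of 2-allyl-2-methylpent-4-enal closes the five-membered ring first and fixes C1. The aldehyde comes from propanenitrile and two equivalents of allyl bromide.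
4. The C5 ketone then serves C4 (isopropyl by acetone aldol, dehydration, conjugate reduction) and C6 (organocerium addition of a C6–C7–C8(=CH2)–C14H2OSi chain).
5. The seven-membered ring closes second by ring-closing metathesis (C8=C9) onto the spare allyl group; dehydration of the C5 carbinol gives C4=C5; desilylation and esterification finish.

Key step: step 3

Remark: lithium enolates and lithiated nitriles are treated as metallated forms of the numbered compounds and carry no number of their own. The stereocentres other than C1 that appear in 8, 9, 11, 21, 22 and 23 are carried as mixtures, since all are removed by step 14.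
Remark: the ligand in step 3 is a single enantiomer of BINAP; which antipode delivers (R)-7 is to be settled by running both.

**Route**

Step 1
Reactants: 1 propanenitrile; 2 allyl bromide (3-bromoprop-1-ene)
Product: 4 2-allyl-2-methylpent-4-enenitrile, via 2-methylpent-4-enenitrile 3 (not isolated)
Conditions: LiN(iPr)2 (1.05 equiv), THF, −78 °C, then 2 (1.05 equiv), −78 → 0 °C; recool to −78 °C, LiN(iPr)2 (1.1 equiv), then a second portion of 2 (1.2 equiv), → rt
Reagents that add atoms: allyl bromide (second equivalent of 2), C=CCBr
Why: Nitrile α-alkylation run twice in one flask, consuming two equivalents of allyl bromide in all: each lithiated nitrile is a small, reactive nucleophile for SN2 attack on the allylic bromide, and the second allylation makes the α-carbon quaternary and prochiral, so no stereocentre remains.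

Step 2
Reactants: 4 2-allyl-2-methylpent-4-enenitrile
Product: 6 2-allyl-2-methylpent-4-enal, via N-aluminio aldimine 5 (not isolated)
Conditions: iBu2AlH (1.2 equiv), CH2Cl2, −78 → 0 °C; then 1 M HCl, 0 °C
Reagents that add atoms: water, O
Why: Partial hydride reduction of a nitrile: one hydride adds to give the N-aluminio aldimine, which is not reduced further at low temperature and is hydrolysed to the aldehyde by aqueous acid; the α-carbon is quaternary, so the aldehyde cannot enolise or condense with itself.

Step 3
Reactants: 6 2-allyl-2-methylpent-4-enal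
Product: 7 (R)-2-allyl-2-methylcyclopentan-1-one
Conditions: [Rh(nbd)(BINAP)]BF4 (5 mol %, the enantiomer that delivers (R)-7), activated with H2 in acetone and then purged with Ar, CH2Cl2 (degassed, 0.1 M), 25 °C
Reagents that add atoms: none
Why: The cationic bisphosphine complex of monovalent rhodium inserts into the aldehyde C–H bond to give an acyl hydride of trivalent rhodium, one allyl alkene binds and inserts into Rh–H with the hydride going to the internal carbon, and C–C reductive elimination from the resulting six-membered acyl rhodacycle forms the C4–C5 bond and frees the catalyst. The closest known reaction type is the rhodium–bisphosphine intramolecular hydroacylation of 4-pentenals to cyclopentanones, which is established for 2,2-disubstituted substrates and for variants that select between enantiotopic groups. The five-membered ring (C1–C5) closes in the formal 5-endo sense, acyl carbon to the terminal alkene carbon, by way of the six-membered metallacycle; the alternative insertion to a five-membered metallacycle and a cyclobutanone is disfavoured. The only new stereocentre is quaternary C1, and it is set by the chiral bisphosphine, which has to choose between the two enantiotopic allyl groups at the alkene-binding and insertion stage, since nothing in the substrate distinguishes them. The step needs this enantiotopic-group selectivity, and chemoselectivity for ring closure over decarbonylation and over double-bond migration in the allyl groups. The quaternary α-carbon helps by speeding ring closure (gem-disubstituent effect) and by leaving no α-hydrogen for enolisation or epimerisation, and the untouched allyl group is kept as the C10–C9 arm.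

Step 4
Reactants: 7 (R)-2-allyl-2-methylcyclopentan-1-one
Product: 8 (2R)-2-allyl-5-(2-hydroxypropan-2-yl)-2-methylcyclopentan-1-one (both C5 epimers)
Conditions: LiN(iPr)2 (1.1 equiv), THF, −78 °C; acetone (3 equiv), −78 °C, 15 min; AcOH, −78 °C
Reagents that add atoms: acetone, CC(C)=O
Why: Directed aldol addition: only C5 of the ketone (daucane C4) carries α-hydrogens, so a single lithium enolate forms, and quenching cold keeps the aldolate from reverting; the new C5 stereocentre is not controlled and is removed in step 5.

Step 5
Reactants: 8 (2R)-2-allyl-5-(2-hydroxypropan-2-yl)-2-methylcyclopentan-1-one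
Product: 10 (R)-2-allyl-2-methyl-5-(propan-2-ylidene)cyclopentan-1-one, via tertiary mesylate 9 (not isolated)
Conditions: MsCl, Et3N, CH2Cl2, 0 °C; then DBU, rt
Reagents that add atoms: none
Why: Sulfonylation of the tertiary aldol hydroxyl followed by base-mediated β-elimination (E1cB through the enolate) gives the conjugated exocyclic enone, and DBU should move any isopropenyl isomer into conjugation; C1 is untouched.

Step 6
Reactants: 10 (R)-2-allyl-2-methyl-5-(propan-2-ylidene)cyclopentan-1-one
Product: 11 (2R)-2-allyl-2-methyl-5-(propan-2-yl)cyclopentan-1-one (both C5 epimers)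
Conditions: Li (2.5 equiv), liquid NH3/THF, t-BuOH (1 equiv), −78 °C; then solid NH4Cl
Reagents that add atoms: none
Why: Dissolving-metal conjugate reduction of an enone: two electrons and one proton give the lithium enolate, which is protonated on quench, while the isolated terminal alkene is not reduced; the C5 configuration is not controlled and is erased in step 14.

Step 7
Reactants: 12 3-bromobut-3-en-1-ol
Product: 13 2-[(3-bromobut-3-en-1-yl)oxy]tetrahydro-2H-pyran (racemic)
Conditions: 3,4-dihydro-2H-pyran, PPTS (cat.), CH2Cl2, rt
Reagents that add atoms: 3,4-dihydro-2H-pyran, C1=COCCC1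
Why: Acid-catalysed addition of the alcohol to the enol ether (tetrahydropyranyl protection) masks the hydroxyl against the organolithium of step 8.

Step 8
Reactants: 13 2-[(3-bromobut-3-en-1-yl)oxy]tetrahydro-2H-pyran
Product: 15 2-methylidene-4-(tetrahydro-2H-pyran-2-yloxy)butan-1-ol, via vinyllithium 14 (not isolated)
Conditions: t-BuLi (2.1 equiv), Et2O, −78 °C; then dry paraformaldehyde, −78 °C → rt; H2O
Reagents that add atoms: paraformaldehyde (as formaldehyde), C=O
Why: Lithium–bromine exchange on the 2-bromoalkene (the second equivalent of t-BuLi destroys the t-BuBr formed) gives a vinyllithium with no β-leaving group, which adds to formaldehyde to install C14 as the allylic alcohol.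

Step 9
Reactants: 15 2-methylidene-4-(tetrahydro-2H-pyran-2-yloxy)butan-1-ol
Product: 16 tert-butyl{[2-methylidene-4-(tetrahydro-2H-pyran-2-yloxy)butyl]oxy}diphenylsilane
Conditions: TBDPSCl, imidazole, DMF, rt
Reagents that add atoms: tert-butyl(chloro)diphenylsilane (TBDPSCl), CC(C)(C)[Si](Cl)(c1ccccc1)c1ccccc1
Why: Imidazole-promoted silylation of the primary allylic alcohol; the tert-butyldiphenylsilyl ether is chosen because it survives the acid of step 10 and the organometallic, metathesis and dehydration steps that follow.

Step 10
Reactants: 16 tert-butyl{[2-methylidene-4-(tetrahydro-2H-pyran-2-yloxy)butyl]oxy}diphenylsilane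
Product: 17 3-{[(tert-butyldiphenylsilyl)oxy]methyl}but-3-en-1-ol
Conditions: PPTS (cat.), MeOH, 45 °C
Reagents that add atoms: none
Why: Mild acid-catalysed transacetalisation to methanol removes the tetrahydropyranyl group, and the acid-stable tert-butyldiphenylsilyl ether stays in place.

Step 11
Reactants: 17 3-{[(tert-butyldiphenylsilyl)oxy]methyl}but-3-en-1-ol
Product: 18 [(4-bromo-2-methylidenebutyl)oxy](tert-butyl)diphenylsilane
Conditions: CBr4, PPh3, CH2Cl2, 0 °C
Reagents that add atoms: carbon tetrabromide, BrC(Br)(Br)Br
Why: Appel reaction: the primary homoallylic alcohol is activated as its oxyphosphonium salt and displaced by bromide under neutral conditions that leave the silyl ether and the alkene alone.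

Step 12
Reactants: 18 [(4-bromo-2-methylidenebutyl)oxy](tert-butyl)diphenylsilane; 11 (2R)-2-allyl-2-methyl-5-(propan-2-yl)cyclopentan-1-one
Product: 21 (2R)-2-allyl-1-(3-{[(tert-butyldiphenylsilyl)oxy]methyl}but-3-en-1-yl)-2-methyl-5-(propan-2-yl)cyclopentan-1-ol (C1/C5 diastereomers), via Grignard reagent 19 (not isolated), via organocerium reagent 20 (not isolated)
Conditions: 18, Mg turnings, THF, rt; transfer onto anhydrous CeCl3, THF, −78 °C, 1 h; then 11, −78 → 0 °C; aq. NH4Cl
Reagents that add atoms: none
Why: Organocerium addition to a ketone: the weakly basic, strongly oxophilic cerium reagent adds to the hindered, enolisable carbonyl instead of deprotonating it, and is expected to enter anti to the C5 isopropyl group, which leaves the C5 hydrogen anti to the new hydroxyl; the carbinol stereocentre is removed in step 14.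

Step 13
Reactants: 21 (2R)-2-allyl-1-(3-{[(tert-butyldiphenylsilyl)oxy]methyl}but-3-en-1-yl)-2-methyl-5-(propan-2-yl)cyclopentan-1-ol
Product: 22 (8aR)-6-{[(tert-butyldiphenylsilyl)oxy]methyl}-8a-methyl-3-(propan-2-yl)-1,2,3,3a,4,5,8,8a-octahydroazulen-3a-ol (C3/C3a diastereomers)
Conditions: second-generation Grubbs catalyst (H2IMes)(PCy3)Cl2Ru=CHPh (5 mol %), CH2Cl2 (5 mM), 40 °C
Reagents that add atoms: none
Why: Ring-closing metathesis between the monosubstituted allyl alkene (where the catalyst loads) and the 1,1-disubstituted alkene closes the seven-membered ring with the trisubstituted C8=C9 double bond and loss of ethylene; the free tertiary alcohol and the silyl ether are tolerated.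

Step 14
Reactants: 22 (8aR)-6-{[(tert-butyldiphenylsilyl)oxy]methyl}-8a-methyl-3-(propan-2-yl)-1,2,3,3a,4,5,8,8a-octahydroazulen-3a-ol
Product: 24 tert-butyl{[(8aR)-8a-methyl-3-(propan-2-yl)-1,2,4,5,8,8a-hexahydroazulen-6-yl]methoxy}diphenylsilane, via chlorosulfite 23 (not isolated)
Conditions: SOCl2 (2 equiv), pyridine, 0 °C
Reagents that add atoms: none
Why: Dehydration of a tertiary alcohol through its chlorosulfite with pyridine as base: elimination should go towards C4, where the hydrogen lies anti to the leaving group and the tetrasubstituted alkene results, because C1 has no hydrogen and the C6 hydrogens lead only to a trisubstituted alkene.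

Step 15
Reactants: 24 tert-butyl{[(8aR)-8a-methyl-3-(propan-2-yl)-1,2,4,5,8,8a-hexahydroazulen-6-yl]methoxy}diphenylsilane
Product: 25 [(8aR)-8a-methyl-3-(propan-2-yl)-1,2,4,5,8,8a-hexahydroazulen-6-yl]methanol, (R)-dauca-4,8-dien-14-ol
Conditions: Bu4NF, THF, 0 °C → rt
Reagents that add atoms: none
Why: Fluoride-mediated cleavage of the silyl ether, driven by the strong Si–F bond, under basic conditions that do not move either double bond.

Step 16
Reactants: 25 [(8aR)-8a-methyl-3-(propan-2-yl)-1,2,4,5,8,8a-hexahydroazulen-6-yl]methanol; 26 vanillic acid (4-hydroxy-3-methoxybenzoic acid)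
Product: 27 [(8aR)-8a-methyl-3-(propan-2-yl)-1,2,4,5,8,8a-hexahydroazulen-6-yl]methyl 4-hydroxy-3-methoxybenzoate (target)
Conditions: 26 (1.2 equiv), PPh3, DIAD (added last, slowly), THF, 0 °C → rt
Reagents that add atoms: none
Why: Mitsunobu esterification: the primary allylic alcohol is activated as its oxyphosphonium salt and displaced at CH2 by the carboxylate, which forms in preference to the phenoxide because the carboxylic acid is by far the more acidic group, so the phenol needs no protection and no stereocentre is involved.

**Compound list**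

1 | propanenitrile | CCC#N | starting material
2 | allyl bromide (3-bromoprop-1-ene) | C=CCBr | starting material
3 | 2-methylpent-4-enenitrile (racemic) | C=CCC(C)C#N | intermediate (not isolated)
4 | 2-allyl-2-methylpent-4-enenitrile | C=CCC(C)(CC=C)C#N | intermediate
5 | N-(diisobutylaluminio) aldimine of 2-allyl-2-methylpent-4-enal | C=CCC(C)(CC=C)C=N[Al](CC(C)C)CC(C)C | intermediate (not isolated)
6 | 2-allyl-2-methylpent-4-enal | C=CCC(C)(CC=C)C=O | intermediate
7 | (R)-2-allyl-2-methylcyclopentan-1-one | C=CC[C@@]1(C)CCCC1=O | intermediate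
8 | (2R)-2-allyl-5-(2-hydroxypropan-2-yl)-2-methylcyclopentan-1-one (C5 epimers) | C=CC[C@@]1(C)CCC(C(C)(C)O)C1=O | intermediate
9 | 2-[(3R)-3-allyl-3-methyl-2-oxocyclopentyl]propan-2-yl methanesulfonate | C=CC[C@@]1(C)CCC(C(C)(C)OS(C)(=O)=O)C1=O | intermediate (not isolated)
10 | (R)-2-allyl-2-methyl-5-(propan-2-ylidene)cyclopentan-1-one | C=CC[C@@]1(C)CCC(=C(C)C)C1=O | intermediate
11 | (2R)-2-allyl-2-methyl-5-(propan-2-yl)cyclopentan-1-one (C5 epimers) | C=CC[C@@]1(C)CCC(C(C)C)C1=O | intermediate
12 | 3-bromobut-3-en-1-ol | C=C(Br)CCO | starting material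
13 | 2-[(3-bromobut-3-en-1-yl)oxy]tetrahydro-2H-pyran (racemic) | C=C(Br)CCOC1CCCCO1 | intermediate
14 | [4-(tetrahydro-2H-pyran-2-yloxy)but-1-en-2-yl]lithium | C=C([Li])CCOC1CCCCO1 | intermediate (not isolated)
15 | 2-methylidene-4-(tetrahydro-2H-pyran-2-yloxy)butan-1-ol | C=C(CO)CCOC1CCCCO1 | intermediate
16 | tert-butyl{[2-methylidene-4-(tetrahydro-2H-pyran-2-yloxy)butyl]oxy}diphenylsilane | C=C(CCOC1CCCCO1)CO[Si](c1ccccc1)(c1ccccc1)C(C)(C)C | intermediate
17 | 3-{[(tert-butyldiphenylsilyl)oxy]methyl}but-3-en-1-ol | C=C(CCO)CO[Si](c1ccccc1)(c1ccccc1)C(C)(C)C | intermediate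
18 | [(4-bromo-2-methylidenebutyl)oxy](tert-butyl)diphenylsilane | C=C(CCBr)CO[Si](c1ccccc1)(c1ccccc1)C(C)(C)C | intermediate
19 | (3-{[(tert-butyldiphenylsilyl)oxy]methyl}but-3-en-1-yl)magnesium bromide | C=C(CC[Mg]Br)CO[Si](c1ccccc1)(c1ccccc1)C(C)(C)C | intermediate (not isolated)
20 | dichloro(3-{[(tert-butyldiphenylsilyl)oxy]methyl}but-3-en-1-yl)cerium, written as RCeCl2 | C=C(CC[Ce](Cl)Cl)CO[Si](c1ccccc1)(c1ccccc1)C(C)(C)C | intermediate (not isolated)
21 | (2R)-2-allyl-1-(3-{[(tert-butyldiphenylsilyl)oxy]methyl}but-3-en-1-yl)-2-methyl-5-(propan-2-yl)cyclopentan-1-ol (C1/C5 diastereomers) | C=CC[C@@]1(C)CCC(C(C)C)C1(O)CCC(=C)CO[Si](c2ccccc2)(c2ccccc2)C(C)(C)C | intermediate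
22 | (8aR)-6-{[(tert-butyldiphenylsilyl)oxy]methyl}-8a-methyl-3-(propan-2-yl)-1,2,3,3a,4,5,8,8a-octahydroazulen-3a-ol (C3/C3a diastereomers) | CC(C)(C)[Si](c1ccccc1)(c1ccccc1)OCC2=CC[C@@]3(C)CCC(C(C)C)C3(O)CC2 | intermediate
23 | chlorosulfite of 22 | CC(C)(C)[Si](c1ccccc1)(c1ccccc1)OCC2=CC[C@@]3(C)CCC(C(C)C)C3(OS(Cl)=O)CC2 | intermediate (not isolated)
24 | tert-butyl{[(8aR)-8a-methyl-3-(propan-2-yl)-1,2,4,5,8,8a-hexahydroazulen-6-yl]methoxy}diphenylsilane | CC(C)(C)[Si](c1ccccc1)(c1ccccc1)OCC2=CC[C@@]3(C)CCC(C(C)C)=C3CC2 | intermediate
25 | [(8aR)-8a-methyl-3-(propan-2-yl)-1,2,4,5,8,8a-hexahydroazulen-6-yl]methanol | OCC1=CC[C@@]2(C)CCC(C(C)C)=C2CC1 | intermediate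
26 | vanillic acid (4-hydroxy-3-methoxybenzoic acid) | COc1cc(C(=O)O)ccc1O | starting material
27 | [(8aR)-8a-methyl-3-(propan-2-yl)-1,2,4,5,8,8a-hexahydroazulen-6-yl]methyl 4-hydroxy-3-methoxybenzoate | COc1cc(C(=O)OCC2=CC[C@@]3(C)CCC(C(C)C)=C3CC2)ccc1O | target

**Step count and risks**

Total step count: 16 (steps 1–16).
Longest linear sequence: 11 steps (steps 1–6 and 12–16 from propanenitrile); the side chain 18 is made in 5 steps (steps 7–11) from 3-bromobut-3-en-1-ol.

Steps most likely to fail:

1. Step 3. The catalyst may discriminate poorly between the two enantiotopic allyl groups, giving low enantiomeric purity. The rhodium hydride may also move the double bonds of the allyl groups before or after ring closure, or the acyl rhodium may lose CO. The fallback sets out from allyl bromide 2 and comes back at ketone 7. Commercial 2-methylcyclopentane-1,3-dione is C-allylated with 2 (aq. NaOH, rt) to give 2-allyl-2-methylcyclopentane-1,3-dione F1. Reduction of one of the two enantiotopic carbonyl groups with baker's yeast (sucrose, water, 30 °C) should give (2S,3S)-2-allyl-3-hydroxy-2-methylcyclopentan-1-one F2. Its quaternary carbon already has the spatial arrangement of 7; the descriptor changes from S to R only because the hydroxyl is later removed. Acylation with 1,1'-thiocarbonyldiimidazole (DMAP, 1,2-dichloroethane, 80 °C) gives O-[(1S,2S)-2-allyl-2-methyl-3-oxocyclopentyl] 1H-imidazole-1-carbothioate F3. Barton–McCombie deoxygenation (Bu3SnH, AIBN, toluene, 110 °C) then gives 7.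

2. Step 14. The elimination may lose regiocontrol, with proton removal from C6 in the seven-membered ring instead of C4, or the tertiary centre may ionise and a group may shift from C1. The fallback sets out from ketone 11 and comes back at silyl ether 24; it fixes the alkene position by enolisation, which can only go towards C4. KN(SiMe3)2 and PhNTf2 (THF, −78 → 0 °C) give (5R)-5-allyl-5-methyl-2-(propan-2-yl)cyclopent-1-en-1-yl trifluoromethanesulfonate F4. Iron-catalysed cross-coupling with Grignard reagent 19 (Fe(acac)3, THF/NMP, −20 → 0 °C) gives tert-butyl({4-[(5R)-5-allyl-5-methyl-2-(propan-2-yl)cyclopent-1-en-1-yl]-2-methylidenebutyl}oxy)diphenylsilane F5. Ring-closing metathesis under the conditions of step 13, in which the tetrasubstituted alkene takes no part, gives 24.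

3. Step 12. The hindered ketone, flanked by a quaternary carbon and an isopropyl-bearing carbon, may be deprotonated at C4 or may not be attacked at all. The fallback sets out from enone 10, which has no α-hydrogen and a flat α-carbon, and comes back at silyl ether 24. 1,2-Addition of organocerium reagent 20 (THF, −78 °C) gives (2R)-2-allyl-1-(3-{[(tert-butyldiphenylsilyl)oxy]methyl}but-3-en-1-yl)-2-methyl-5-(propan-2-ylidene)cyclopentan-1-ol F6. Ring-closing metathesis as in step 13 gives (8aR)-6-{[(tert-butyldiphenylsilyl)oxy]methyl}-8a-methyl-3-(propan-2-ylidene)-1,2,3,3a,4,5,8,8a-octahydroazulen-3a-ol F7. Ionic hydrogenolysis with allylic transposition (Et3SiH, CF3CO2H, CH2Cl2, −40 °C) then gives 24: the allyl cation formed on loss of the tertiary hydroxyl should take hydride at the open CMe2 end and not at the crowded ring carbon.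

Further compounds
F1 | step 3 | 2-allyl-2-methylcyclopentane-1,3-dione | C=CCC1(C)C(=O)CCC1=O
F2 | step 3 | (2S,3S)-2-allyl-3-hydroxy-2-methylcyclopentan-1-one | C=CC[C@@]1(C)[C@@H](O)CCC1=O
F3 | step 3 | O-[(1S,2S)-2-allyl-2-methyl-3-oxocyclopentyl] 1H-imidazole-1-carbothioate | C=CC[C@@]1(C)[C@@H](OC(=S)n2ccnc2)CCC1=O
F4 | step 14 | (5R)-5-allyl-5-methyl-2-(propan-2-yl)cyclopent-1-en-1-yl trifluoromethanesulfonate | C=CC[C@@]1(C)CCC(C(C)C)=C1OS(=O)(=O)C(F)(F)F
F5 | step 14 | tert-butyl({4-[(5R)-5-allyl-5-methyl-2-(propan-2-yl)cyclopent-1-en-1-yl]-2-methylidenebutyl}oxy)diphenylsilane | C=CC[C@@]1(C)CCC(C(C)C)=C1CCC(=C)CO[Si](c2ccccc2)(c2ccccc2)C(C)(C)C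
F6 | step 12 | (2R)-2-allyl-1-(3-{[(tert-butyldiphenylsilyl)oxy]methyl}but-3-en-1-yl)-2-methyl-5-(propan-2-ylidene)cyclopentan-1-ol | C=CC[C@@]1(C)CCC(=C(C)C)C1(O)CCC(=C)CO[Si](c2ccccc2)(c2ccccc2)C(C)(C)C
F7 | step 12 | (8aR)-6-{[(tert-butyldiphenylsilyl)oxy]methyl}-8a-methyl-3-(propan-2-ylidene)-1,2,3,3a,4,5,8,8a-octahydroazulen-3a-ol | CC(C)(C)[Si](c1ccccc1)(c1ccccc1)OCC2=CC[C@@]3(C)CCC(=C(C)C)C3(O)CC2
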